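The constants of the proposed steps were hidden from me, so I started from a balance that needs none: on the proposed steps, each coupling partner either enters the catalyst cycle and yields one product, or meets protic impurity and becomes quenched reagent.

| flask | substrate | coupling partner | protic impurity | free catalyst | temperature | remark | time |
|---|---|---|---|---|---|---|---|
| winter | 0.80 M | 0.84 M | 0.80 M | 40 mM | 20 °C | the very flask that is asked about, followed so far |  |
| autumn | 0.54 M | 0.84 M | 0.80 M | 40 mM | 5 °C | run made earlier |  |
| flask | 0.80 M | 0.840 M | 0.800 M | 40 mM | 20 °C |  | 15 min |

| run | time / min | product / % |
|---|---|---|
| winter | 1.50 | 35.7 |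
| winter | 4.00 | 35.7 |
| winter | 8.00 | 33.2 |
| winter | 12.0 | 34.0 |
| autumn | 0.667 | 25.9 |
| autumn | 1.33 | 45.6 |
| autumn | 2.00 | 50.5 |
| autumn | 3.00 | 49.5 |

(scatter of a reading: 1 percentage point)

- Wednesday's: at 15 min take out 90% of the product then present, then wait 5.0 min
- Sunday's: at 15 min raise the temperature by 15 K, then wait 5.0 min
- Monday's: at 15 min add coupling partner, 50.0% of the amount charged, then wait 5.0 min
- Saturday's: at 15 min add free catalyst, 50.0% of the amount charged, then wait 5.0 min
- Thursday's: change nothing and wait 5.0 min more

- product taken out counts as made
- what was read earlier has a scatter of 1 percentage point, one standard deviation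
- steps that have been proposed: coupling partner + free catalyst -> catalyst intermediate A; catalyst intermediate C -> free catalyst + product; catalyst intermediate A <-> by-product + catalyst intermediate B; coupling partner + protic impurity -> quenched reagent; substrate + catalyst intermediate B <-> catalyst intermediate C
- additions bring no volume worth counting

1. product, in percent of the substrate first charged, at 15 min
2. the remedy with the largest gain of product, or "none" below 2 percentage points (Wednesday's / Sunday's / Monday's / Saturday's / Thursday's / none)
3. product present, with what was taken out counted in, in percent of the substrate first charged, after Wednesday's
4. product present, with what was taken out counted in, in percent of the substrate first charged, after Saturday's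

1. The winter readings showed no trend beyond their scatter, so I averaged them to a plateau of 34.7% of the substrate, which was my figure for the flask at 15 min, and which equals 33.0% of the partner charged. My doubt was that something else had stopped the winter flask, but 65.3% of its substrate stood unused, and the autumn run, with less substrate and colder, gave 32.1% of its partner as product. I therefore took the partner as the limiting reagent and expected Wednesday's and Saturday's to leave the plateau where it was.

2. On that balance the remaining 67.0% of the partner in the winter flask had gone to the impurity, which by my reckoning left 29.7% of the impurity charge, and the mean of that level and the full charge was 64.8%. The proposed quench step carries the impurity in its rate and the catalyst steps do not, so the ratio of the two rates at any moment should follow the impurity then present. I therefore defined the waste factor, a selectivity factor, as quenched reagent made per product made, divided by the mean fraction of the impurity charge present: 3.13. My objection was that this figure is an average over the winter run, at one catalyst charge and one partner charge, so I held its use elsewhere as an assumption.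

3. For Monday's I first kept the impurity at 29.7%, which gave a productive share of 51.9% and a gain of 27 percentage points. But the impurity falls as it is quenched, and that share would take it to 4.37%. The mean of these two levels gave a share of 65.2% and a gain of 34 points. This overstates the fall, so I expected a gain between the two and chose Monday's.

4. The forecast gave 34.6% (33.8% to 35.4%), 34.6% after Wednesday's and 34.6% after Saturday's, and chose Monday's, reasoning that “The coupling partner is exhausted”.

5. The flask gave 36.6%, 36.6% after Wednesday's and 36.6% after Saturday's, and the best remedy was Monday's, with a gain of 33 points.

    coupling partner + free catalyst → catalyst intermediate A (k = 23.0 L mol⁻¹ s⁻¹, Ea = 37.0 kJ mol⁻¹)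
    catalyst intermediate C → free catalyst + product (k = 10.0 s⁻¹, Ea = 66.0 kJ mol⁻¹)
    catalyst intermediate A ⇌ by-product + catalyst intermediate B (K = 0.970 M, k = 0.970 s⁻¹, Ea = 66.0 kJ mol⁻¹, ΔH = −38.0 kJ mol⁻¹)
    coupling partner + protic impurity → quenched reagent (k = 0.250 L mol⁻¹ s⁻¹, Ea = 53.0 kJ mol⁻¹)
    substrate + catalyst intermediate B ⇌ catalyst intermediate C (K = 2.80 L mol⁻¹, k = 1.20 L mol⁻¹ s⁻¹, Ea = 45.0 kJ mol⁻¹, ΔH = −48.0 kJ mol⁻¹)
    (constants at 20 °C)

The quench is the main reason for the flask's shortfall: the run without that step gave 100% against 36.6%. Monday's gain lay inside the bracket set by the waste factor, between 27 points and 34 points. In the same flask with 0.20 M of protic impurity, the factor, with the impurity level taken as the mean of that charge and zero, asks for 118% of that impurity charge, more than stood there, so I capped the quench at the charge and reckoned 80.0%; that flask gave 80.4%, with 1.57% of its impurity left.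

(The data stem from a simulated flask for an exercise; the scatter is artificial.)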